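**Plan**

1. Feature and key cut: the free tertiary OH on C3, flanked by its CH2OAc branch (C3') and the acetoxy methine C2 and bonded to the ketal carbon C4 of the 2,8-dioxabicyclo[3.2.1]octane ring, is read as a spiro oxirane on C3/C3' opened by acetate. Both oxirane C–O bonds are cut back to a C3 methylidene beside the free C2 carbinol (C1 = benzylic CH2, C7 = methyl-bearing bridgehead, C9 = allylic ketal methine).
2. Further cuts: C3=CH2 (from a C3 ketone), the C4–O ketal bond to the C9 oxygen, the C3–C4 bond (5-lithio-2,3-dihydrofuran + α-silyloxy aldehyde), the C9–C10 bond (alkenyllithium + Weinreb amide) and the aryl–C1 bond (aryl Grignard + glycidate).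
3. Forward: the oxolane ring (O–C4–C5–C6–C7) comes first, from linalool by ozonolysis. The chain is then joined at C9–C10 and at C3–C4. The 1,3-dioxane ring of the cage closes by acid ketalization. The oxirane closes in the key step and is opened by acetate.
4. Stereochemistry: C7 from (R)-linalool, C2 from methyl (R)-glycidate, C9 by CBS reduction, C4 by the bridged geometry, C3 by the C2-hydroxyl-directed epoxidation, the C10=C11 E geometry by syn-carboalumination.

Key step: step 19

Remark: "Cage" below means (1R,3S,5R)-3-[(1E)-2,6-dimethylhepta-1,5-dien-1-yl]-5-methyl-2,8-dioxabicyclo[3.2.1]octan-1-yl (cage C1 = C4, cage C3 = C9, cage C5 = C7), and commercial (R)-linalool is assumed to be used in enantiomerically enriched form.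

**Route**

Step 1
Reactants: 1 6-methylhept-5-en-2-one
Product: 3 6-methylhept-5-en-1-yne, via enol phosphate 2 (not isolated)
Conditions: LiN(i-Pr)2, THF, −78 °C; ClP(O)(OEt)2, −78 °C to rt; then LiN(i-Pr)2 (2.3 equiv), −78 °C to rt; H2O
Reagents that add atoms: none
Why: Kinetic deprotonation at the methyl group gives the less substituted enolate, and its diethyl enol phosphate undergoes base-induced elimination to the terminal alkyne (methyl ketone to alkyne conversion through the enol phosphate).

Step 2
Reactants: 3 6-methylhept-5-en-1-yne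
Product: 5 (1E)-1-iodo-2,6-dimethylhepta-1,5-diene, via alkenylalane 4 (not isolated)
Conditions: Me3Al, Cp2ZrCl2 (0.25 equiv), CH2Cl2, 0 °C to rt; then I2, THF, −30 to 0 °C
Reagents that add atoms: trimethylaluminium, C[Al](C)C; iodine, II
Why: Negishi zirconium-catalysed carboalumination adds methyl and aluminium syn across the alkyne with aluminium on the terminal carbon, and iodinolysis of the carbon–aluminium bond with retention fixes the E trisubstituted alkene that becomes C10=C11.

Step 3
Reactants: 6 1-bromo-2,5-dimethoxy-4-methylbenzene; 7 methyl (2R)-oxirane-2-carboxylate [methyl (R)-glycidate]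
Product: 9 methyl (2R)-3-(2,5-dimethoxy-4-methylphenyl)-2-hydroxypropanoate, via aryl Grignard reagent 8 (not isolated)
Conditions: Mg, THF, reflux; then CuI (copper monoiodide, 10 mol%), 7, THF, −40 to −20 °C; aq. NH4Cl
Reagents that add atoms: none
Why: Copper-catalysed Grignard opening of the epoxide (SN2 at the unsubstituted CH2, faster than addition to the ester at low temperature) forms the aryl–C1 bond and leaves the C2–O bond untouched, so the R center of the glycidate becomes C2 of the target.

Step 4
Reactants: 9 methyl (2R)-3-(2,5-dimethoxy-4-methylphenyl)-2-hydroxypropanoate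
Product: 10 methyl (2R)-2-[(tert-butyldimethylsilyl)oxy]-3-(2,5-dimethoxy-4-methylphenyl)propanoate
Conditions: t-BuMe2SiCl, imidazole, DMF, rt
Reagents that add atoms: tert-butyldimethylsilyl chloride, CC(C)(C)[Si](C)(C)Cl
Why: Silylation of the secondary hydroxyl gives a C2 protecting group that later comes off with fluoride, which avoids an oxidative deprotection in the presence of the electron-rich arene.

Step 5
Reactants: 10 methyl (2R)-2-[(tert-butyldimethylsilyl)oxy]-3-(2,5-dimethoxy-4-methylphenyl)propanoate
Product: 11 (2R)-2-[(tert-butyldimethylsilyl)oxy]-3-(2,5-dimethoxy-4-methylphenyl)propanal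
Conditions: i-Bu2AlH (1.1 equiv), CH2Cl2, −78 °C; MeOH, then aq. KNaC4H4O6 (potassium sodium tartrate)
Reagents that add atoms: none
Why: Partial reduction of the α-silyloxy ester by the aluminium hydride stops at the aldehyde because the chelated aluminium hemiacetal survives at −78 °C until the quench, and C2 is not touched.

Step 6
Reactants: 12 (R)-linalool
Product: 14 (2R)-2-ethenyl-5-methoxy-2-methyloxolane (both anomers), via lactol 13 (not isolated)
Conditions: O3 (one equivalent), CH2Cl2, −78 °C; Me2S, −78 °C to rt; then MeOH, pyridinium p-toluenesulfonate (cat.), rt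
Reagents that add atoms: methanol, CO
Why: Ozonolysis with reductive work-up cleaves the electron-rich trisubstituted alkene much faster than the vinyl group, the γ-hydroxy aldehyde closes to the five-membered lactol (the oxolane ring C4–C7 of the cage, with C7 taken unchanged from linalool), and acid-catalysed acetalization masks C4 as the methyl acetal.

Step 7
Reactants: 14 (2R)-2-ethenyl-5-methoxy-2-methyloxolane
Product: 16 2-[(2R)-5-methoxy-2-methyloxolan-2-yl]ethan-1-ol, via B-alkyl-9-BBN 15 (not isolated)
Conditions: 9-BBN, THF, 0 °C to rt; then NaOH, H2O2, 0 °C to rt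
Reagents that add atoms: hydrogen peroxide, OO
Why: Anti-Markovnikov hydroboration–oxidation with the bulky borane places oxygen on the terminal vinyl carbon (C9), and the basic oxidation leaves the acetal intact.

Step 8
Reactants: 16 2-[(2R)-5-methoxy-2-methyloxolan-2-yl]ethan-1-ol
Product: 17 [(2R)-5-methoxy-2-methyloxolan-2-yl]acetic acid
Conditions: TEMPO (2,2,6,6-tetramethylpiperidin-1-oxyl, cat.), NaClO2, NaOCl (cat.), MeCN, NaH2PO4/Na2HPO4 buffer (pH 6.7), 35 °C
Reagents that add atoms: sodium chlorite, [Na+].[O-]Cl=O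
Why: Oxoammonium oxidation to the aldehyde followed in the same pot by chlorite (Pinnick-type) oxidation gives the acid at a near-neutral pH that the acetal tolerates, and it is run here because no alkene is yet present; the acid is used at once.

Step 9
Reactants: 17 [(2R)-5-methoxy-2-methyloxolan-2-yl]acetic acid
Product: 18 N-methoxy-2-[(2R)-5-methoxy-2-methyloxolan-2-yl]-N-methylacetamide
Conditions: 1,1'-carbonyldiimidazole, CH2Cl2, 0 °C to rt; then MeNH(OMe)·HCl, rt
Reagents that add atoms: N,O-dimethylhydroxylamine hydrochloride, CNOC.Cl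
Why: Amide coupling through the acyl imidazolide under non-acidic conditions gives the Weinreb amide whose carbonyl carbon is C9.

Step 10
Reactants: 18 N-methoxy-2-[(2R)-5-methoxy-2-methyloxolan-2-yl]-N-methylacetamide
Product: 19 N-methoxy-N-methyl-2-[(2R)-2-methyl-2,3-dihydrofuran-2-yl]acetamide
Conditions: Me3SiOTf, i-Pr2NEt, CH2Cl2, −20 °C to rt
Reagents that add atoms: none
Why: Silyl triflate/amine-mediated elimination of an acetal to an enol ether, in which ionisation to the cyclic oxocarbenium ion and loss of a hydrogen from the only β-position (ring CH2) give the 2,3-dihydrofuran, and it is placed here because no hydroxyl or silyl ether is yet within reach of C4 to trap that cation as a bridged acetal.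

Step 11
Reactants: 19 N-methoxy-N-methyl-2-[(2R)-2-methyl-2,3-dihydrofuran-2-yl]acetamide; 5 (1E)-1-iodo-2,6-dimethylhepta-1,5-diene
Product: 21 (3E)-4,8-dimethyl-1-[(2R)-2-methyl-2,3-dihydrofuran-2-yl]nona-3,7-dien-2-one, via alkenyllithium 20 (not isolated)
Conditions: 5, t-BuLi (2 equiv), Et2O, −78 °C; then 19, THF, −78 to −20 °C; NaH2PO4/Na2HPO4 buffer (pH 7)
Reagents that add atoms: none
Why: Iodine–lithium exchange proceeds with retention of the E geometry and the Weinreb ketone synthesis (stable chelated tetrahedral adduct, no over-addition) forms the C9–C10 bond, the base-sensitive β-(vinyloxy) enone being carried on without delay.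

Step 12
Reactants: 21 (3E)-4,8-dimethyl-1-[(2R)-2-methyl-2,3-dihydrofuran-2-yl]nona-3,7-dien-2-one
Product: 22 (2S,3E)-4,8-dimethyl-1-[(2R)-2-methyl-2,3-dihydrofuran-2-yl]nona-3,7-dien-2-ol
Conditions: (R)-Me-CBS [(R)-1-methyl-3,3-diphenyltetrahydro-1H,3H-pyrrolo[1,2-c][1,3,2]oxazaborole, 0.5 equiv], catecholborane, toluene, −78 °C; MeOH, then aq. NaOH wash
Reagents that add atoms: none
Why: Corey–Bakshi–Shibata reduction of the enone, in which the alkenyl group acts as the large substituent so that the (R)-catalyst should deliver hydride to the face that sets C9 as S, while catecholborane at low temperature avoids hydroboration and conjugate reduction and spares the enol ether.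

Step 13
Reactants: 22 (2S,3E)-4,8-dimethyl-1-[(2R)-2-methyl-2,3-dihydrofuran-2-yl]nona-3,7-dien-2-ol
Product: 23 triethylsilyl ether of 22
Conditions: Et3SiCl, imidazole, CH2Cl2, 0 °C
Reagents that add atoms: chlorotriethylsilane, CC[Si](Cl)(CC)CC
Why: Silylation shields the C9 hydroxyl from the alkyllithium of the next step with a group that mild acid removes during the ketalization.

Step 14
Reactants: 23 triethylsilyl ether of 22; 11 (2R)-2-[(tert-butyldimethylsilyl)oxy]-3-(2,5-dimethoxy-4-methylphenyl)propanal
Product: 25 C3 carbinol adduct (2R, C3 epimers; 4,5-dihydrofuran-2-yl carbinol), via lithiated dihydrofuran 24 (not isolated)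
Conditions: 23, t-BuLi (1.3 equiv), THF, −78 to 0 °C; then 11, −78 °C; NaH2PO4/Na2HPO4 buffer (pH 7) at −78 °C
Reagents that add atoms: none
Why: α-Lithiation of the cyclic enol ether at its oxygen-bearing vinyl carbon (C4) and 1,2-addition to the α-silyloxy aldehyde form the C3–C4 bond, the new C3 carbinol arises as a mixture that step 16 erases, and the cold quench prevents silyl migration from the C2 oxygen.

Step 15
Reactants: 25 C3 carbinol adduct
Product: 26 (1RS,2R)-2-[(tert-butyldimethylsilyl)oxy]-1-Cage-3-(2,5-dimethoxy-4-methylphenyl)propan-1-ol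
Conditions: pyridinium p-toluenesulfonate (cat.), MeOH/CH2Cl2, 0 °C to rt
Reagents that add atoms: none
Why: Mild acid removes the allylic triethylsilyl ether (the hindered tert-butyldimethylsilyl ether stays) and protonates the enol ether at C5 to the C4 oxocarbenium ion, which the C9 hydroxyl traps in a six-membered ring closure (intramolecular ketalization) to give the 2,8-dioxabicyclo[3.2.1]octane, C4 forming only with the configuration that the C8 arm on C7 allows and the 9S center placing the dienyl group equatorial.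

Step 16
Reactants: 26 cage alcohol (C3 epimers)
Product: 27 (2R)-2-[(tert-butyldimethylsilyl)oxy]-1-Cage-3-(2,5-dimethoxy-4-methylphenyl)propan-1-one
Conditions: Dess–Martin periodinane, NaHCO3, CH2Cl2, rt
Reagents that add atoms: none
Why: Dess–Martin oxidation converts both C3 epimers into one ketone under buffered, non-basic conditions that leave the α-silyloxy center C2 and the ketal untouched.

Step 17
Reactants: 27 C3 ketone
Product: 28 tert-butyl{[(2R)-3-Cage-1-(2,5-dimethoxy-4-methylphenyl)but-3-en-2-yl]oxy}dimethylsilane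
Conditions: Cp2TiMe2 (3 equiv), toluene, 65 °C, dark
Reagents that add atoms: dimethyltitanocene, [CH3-].[CH3-].c1cc[cH-]c1.c1cc[cH-]c1.[Ti+4]
Why: Petasis methylenation, in which the titanium methylidene formed by loss of methane adds to the carbonyl and cycloreverts to the C3 methylidene, is neither basic nor acidic and should therefore not epimerise C2 or open the ketal as a phosphorus ylide might.

Step 18
Reactants: 28 silyl ether of the allylic alcohol
Product: 29 (2R)-3-Cage-1-(2,5-dimethoxy-4-methylphenyl)but-3-en-2-ol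
Conditions: Bu4NF, THF, 0 °C to rt
Reagents that add atoms: none
Why: Fluoride-mediated desilylation frees the C2 hydroxyl that must direct the epoxidation, and the ketal, the alkenes and the aryl ethers are inert to fluoride.

Step 19
Reactants: 29 (2R)-3-Cage-1-(2,5-dimethoxy-4-methylphenyl)but-3-en-2-ol
Product: 30 (1R)-1-[(2S)-2-Cage-oxiran-2-yl]-2-(2,5-dimethoxy-4-methylphenyl)ethan-1-ol (erythro spiro epoxide on C3)
Conditions: VO(acac)2 (10 mol%), t-BuOOH (1.5 equiv, in decane), CH2Cl2, 0 °C to rt
Reagents that add atoms: tert-butyl hydroperoxide, CC(C)(C)OO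
Why: t-BuOOH oxidises VO(acac)2 to a pentavalent vanadium species that binds the C2 alkoxide and the alkylperoxide, and the activated peroxide oxygen is passed to the adjacent C3=CH2 bond in one concerted transfer, so both C–O bonds of the spiro oxirane form together. The closest known reaction type is the vanadium-catalysed, hydroxyl-directed epoxidation of 2-substituted secondary allylic alcohols, which is erythro-selective. The only ring closed is the oxirane, by concerted oxygen-atom transfer to the alkene (a [2+1] addition) and not by a stepwise displacement. The new stereocenter C3 is controlled by the C2 carbinol through the metal template: allylic 1,2-strain between the cage on C3 and the substituents on C2 places the C2 hydrogen in the alkene plane beside the cage and the arylmethyl group on the face away from vanadium, so oxygen is delivered to the face that gives the 2R,3S (erythro) epoxy alcohol, the C2/C3 relationship of the target. The step needs facial selectivity, secured by that strain and the bound hydroxyl, and chemoselectivity for the methylidene over the two trisubstituted alkenes of the tail and the electron-rich arene, secured because only the methylidene is allylic to a free hydroxyl and vanadium/t-BuOOH leaves unbound alkenes essentially untouched. The neutral conditions also spare the ketal.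

Step 20
Reactants: 30 erythro epoxy alcohol
Product: 31 (2S,3R)-2-Cage-4-(2,5-dimethoxy-4-methylphenyl)-2,3-dihydroxybutyl acetate
Conditions: CsOAc, AcOH, DMF, 70 °C
Reagents that add atoms: acetic acid, CC(=O)O
Why: SN2 epoxide opening by acetate at the unsubstituted CH2 terminus releases the ring strain and installs the primary acetate while the C3–O bond, and with it the C3 configuration, stays untouched; the acetic acid buffer suppresses Payne rearrangement, and acetyl migration to the C2 hydroxyl would be harmless because step 21 acetylates that position.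

Step 21
Reactants: 31 primary acetate diol
Product: 32 (2S,3R)-3-(acetyloxy)-2-Cage-4-(2,5-dimethoxy-4-methylphenyl)-2-hydroxybutyl acetate
Conditions: Ac2O, pyridine, 4-(dimethylamino)pyridine (cat.), CH2Cl2, 0 °C to rt
Reagents that add atoms: acetic anhydride, CC(=O)OC(C)=O
Why: Nucleophile-catalysed acetylation esterifies the secondary C2 hydroxyl, whereas the tertiary C3 hydroxyl next to the ketal carbon is too hindered to react under these conditions.

Step 22
Reactants: 32 diacetate dimethyl ether
Product: 34 CNP0160303.2, (2S,3R)-3-(acetyloxy)-2-Cage-4-(2,5-dihydroxy-4-methylphenyl)-2-hydroxybutyl acetate, via quinone 33 (not isolated)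
Conditions: (NH4)2Ce(NO3)6 (2.5 equiv), MeCN/H2O, 0 °C; then aq. Na2S2O4, EtOAc, rt
Reagents that add atoms: water, O
Why: Oxidative demethylation of the hydroquinone dimethyl ether by tetravalent cerium gives the para-quinone (its oxygens come from water and the methyl groups leave as methanol) faster than the isolated alkenes are attacked, and dithionite then reduces the quinone to the hydroquinone of the target.

**Compound list**

1 | 6-methylhept-5-en-2-one | CC(=O)CCC=C(C)C | starting material
2 | diethyl 6-methylhepta-1,5-dien-2-yl phosphate | C=C(CCC=C(C)C)OP(=O)(OCC)OCC | intermediate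
3 | 6-methylhept-5-en-1-yne | C#CCCC=C(C)C | intermediate
4 | [(1E)-2,6-dimethylhepta-1,5-dien-1-yl]dimethylalane | C[Al](C)/C=C(\C)CCC=C(C)C | intermediate
5 | (1E)-1-iodo-2,6-dimethylhepta-1,5-diene | I/C=C(\C)CCC=C(C)C | intermediate
6 | 1-bromo-2,5-dimethoxy-4-methylbenzene | COc1cc(Br)c(OC)cc1C | starting material
7 | methyl (2R)-oxirane-2-carboxylate, methyl (R)-glycidate | COC(=O)[C@H]1CO1 | starting material
8 | (2,5-dimethoxy-4-methylphenyl)magnesium bromide | COc1cc([Mg]Br)c(OC)cc1C | intermediate
9 | methyl (2R)-3-(2,5-dimethoxy-4-methylphenyl)-2-hydroxypropanoate | COC(=O)[C@H](O)Cc1cc(OC)c(C)cc1OC | intermediate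
10 | methyl (2R)-2-[(tert-butyldimethylsilyl)oxy]-3-(2,5-dimethoxy-4-methylphenyl)propanoate | COC(=O)[C@H](O[Si](C)(C)C(C)(C)C)Cc1cc(OC)c(C)cc1OC | intermediate
11 | (2R)-2-[(tert-butyldimethylsilyl)oxy]-3-(2,5-dimethoxy-4-methylphenyl)propanal | O=C[C@H](O[Si](C)(C)C(C)(C)C)Cc1cc(OC)c(C)cc1OC | intermediate
12 | (R)-linalool, (3R)-3,7-dimethylocta-1,6-dien-3-ol | CC(C)=CCC[C@](C)(C=C)O | starting material
13 | (5R)-5-ethenyl-5-methyloxolan-2-ol (lactol, both anomers) | OC1CC[C@](C)(C=C)O1 | intermediate
14 | (2R)-2-ethenyl-5-methoxy-2-methyloxolane (both anomers) | COC1CC[C@](C)(C=C)O1 | intermediate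
15 | 9-[2-(5-methoxy-2-methyloxolan-2-yl)ethyl]-9-borabicyclo[3.3.1]nonane (quaternary center arranged as in 14) | COC1CC[C@](C)(CCB2C3CCCC2CCC3)O1 | intermediate
16 | 2-[(2R)-5-methoxy-2-methyloxolan-2-yl]ethan-1-ol | COC1CC[C@](C)(CCO)O1 | intermediate
17 | [(2R)-5-methoxy-2-methyloxolan-2-yl]acetic acid | COC1CC[C@](C)(CC(=O)O)O1 | intermediate
18 | N-methoxy-2-[(2R)-5-methoxy-2-methyloxolan-2-yl]-N-methylacetamide | COC1CC[C@](C)(CC(=O)N(C)OC)O1 | intermediate
19 | N-methoxy-N-methyl-2-[(2R)-2-methyl-2,3-dihydrofuran-2-yl]acetamide | C1=CC[C@](C)(CC(=O)N(C)OC)O1 | intermediate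
20 | [(1E)-2,6-dimethylhepta-1,5-dien-1-yl]lithium | [Li]/C=C(\C)CCC=C(C)C | intermediate
21 | (3E)-4,8-dimethyl-1-[(2R)-2-methyl-2,3-dihydrofuran-2-yl]nona-3,7-dien-2-one | C1=CC[C@](C)(CC(=O)/C=C(\C)CCC=C(C)C)O1 | intermediate
22 | (2S,3E)-4,8-dimethyl-1-[(2R)-2-methyl-2,3-dihydrofuran-2-yl]nona-3,7-dien-2-ol | C1=CC[C@](C)(C[C@H](O)/C=C(\C)CCC=C(C)C)O1 | intermediate
23 | triethyl({(2S,3E)-4,8-dimethyl-1-[(2R)-2-methyl-2,3-dihydrofuran-2-yl]nona-3,7-dien-2-yl}oxy)silane | C1=CC[C@](C)(C[C@H](O[Si](CC)(CC)CC)/C=C(\C)CCC=C(C)C)O1 | intermediate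
24 | {(5R)-5-[(2S,3E)-4,8-dimethyl-2-(triethylsilyloxy)nona-3,7-dien-1-yl]-5-methyl-4,5-dihydrofuran-2-yl}lithium | [Li]C1=CC[C@](C)(C[C@H](O[Si](CC)(CC)CC)/C=C(\C)CCC=C(C)C)O1 | intermediate
25 | (1RS,2R)-2-[(tert-butyldimethylsilyl)oxy]-3-(2,5-dimethoxy-4-methylphenyl)-1-{(5R)-5-[(2S,3E)-4,8-dimethyl-2-(triethylsilyloxy)nona-3,7-dien-1-yl]-5-methyl-4,5-dihydrofuran-2-yl}propan-1-ol | OC([C@H](O[Si](C)(C)C(C)(C)C)Cc1cc(OC)c(C)cc1OC)C1=CC[C@](C)(C[C@H](O[Si](CC)(CC)CC)/C=C(\C)CCC=C(C)C)O1 | intermediate
26 | (1RS,2R)-2-[(tert-butyldimethylsilyl)oxy]-1-Cage-3-(2,5-dimethoxy-4-methylphenyl)propan-1-ol | OC([C@H](O[Si](C)(C)C(C)(C)C)Cc1cc(OC)c(C)cc1OC)[C@]12CC[C@](C)(C[C@@H](/C=C(\C)CCC=C(C)C)O1)O2 | intermediate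
27 | (2R)-2-[(tert-butyldimethylsilyl)oxy]-1-Cage-3-(2,5-dimethoxy-4-methylphenyl)propan-1-one | O=C([C@H](O[Si](C)(C)C(C)(C)C)Cc1cc(OC)c(C)cc1OC)[C@]12CC[C@](C)(C[C@@H](/C=C(\C)CCC=C(C)C)O1)O2 | intermediate
28 | tert-butyl{[(2R)-3-Cage-1-(2,5-dimethoxy-4-methylphenyl)but-3-en-2-yl]oxy}dimethylsilane | C=C([C@H](O[Si](C)(C)C(C)(C)C)Cc1cc(OC)c(C)cc1OC)[C@]12CC[C@](C)(C[C@@H](/C=C(\C)CCC=C(C)C)O1)O2 | intermediate
29 | (2R)-3-Cage-1-(2,5-dimethoxy-4-methylphenyl)but-3-en-2-ol | C=C([C@H](O)Cc1cc(OC)c(C)cc1OC)[C@]12CC[C@](C)(C[C@@H](/C=C(\C)CCC=C(C)C)O1)O2 | intermediate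
30 | (1R)-1-[(2S)-2-Cage-oxiran-2-yl]-2-(2,5-dimethoxy-4-methylphenyl)ethan-1-ol | O3C[C@]3([C@H](O)Cc4cc(OC)c(C)cc4OC)[C@]12CC[C@](C)(C[C@@H](/C=C(\C)CCC=C(C)C)O1)O2 | intermediate
31 | (2S,3R)-2-Cage-4-(2,5-dimethoxy-4-methylphenyl)-2,3-dihydroxybutyl acetate | CC(=O)OC[C@](O)([C@H](O)Cc1cc(OC)c(C)cc1OC)[C@]12CC[C@](C)(C[C@@H](/C=C(\C)CCC=C(C)C)O1)O2 | intermediate
32 | (2S,3R)-3-(acetyloxy)-2-Cage-4-(2,5-dimethoxy-4-methylphenyl)-2-hydroxybutyl acetate | CC(=O)OC[C@](O)([C@H](OC(C)=O)Cc1cc(OC)c(C)cc1OC)[C@]12CC[C@](C)(C[C@@H](/C=C(\C)CCC=C(C)C)O1)O2 | intermediate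
33 | (2S,3R)-3-(acetyloxy)-2-Cage-2-hydroxy-4-(4-methyl-3,6-dioxocyclohexa-1,4-dien-1-yl)butyl acetate | CC(=O)OC[C@](O)([C@H](OC(C)=O)CC1=CC(=O)C(C)=CC1=O)[C@]12CC[C@](C)(C[C@@H](/C=C(\C)CCC=C(C)C)O1)O2 | intermediate
34 | CNP0160303.2, (2S,3R)-3-(acetyloxy)-2-Cage-4-(2,5-dihydroxy-4-methylphenyl)-2-hydroxybutyl acetate | CC(=O)OC[C@](O)([C@@H](Cc1cc(O)c(C)cc1O)OC(C)=O)[C@]12CC[C@](C)(C[C@@H](/C=C(\C)CCC=C(C)C)O1)O2 | target

**Step count and risks**

Total steps: 22. Longest linear sequence: 17 steps (steps 6 to 22, from (R)-linalool).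

Steps most likely to fail:

Step 14. Metalation of 23 may be eroded by competing deprotonation at the allylic silyloxy methine, and the hindered vinyllithium may enolise the α-silyloxy aldehyde or provoke silyl migration, so that the union stalls. The fallback reverses the polarity of the C3–C4 bond; it sets out from 23 and 11 and comes back at 28. The enol ether of 23 is oxidised with (C5H5NH)[CrO3Cl] in CH2Cl2 to the γ-lactone F1. Aldehyde 11 is homologated with the Ohira–Bestmann reagent (K2CO3, MeOH) to the terminal alkyne F2, and bromoboration with B-bromo-9-BBN followed by protonolysis with acetic acid gives the 2-bromoalkene F3. Bromine–lithium exchange on F3 (t-BuLi, Et2O, −78 °C) and addition to F1 give the hydroxy enone F4 (in equilibrium with its lactol). Pyridinium p-toluenesulfonate in MeOH/CH2Cl2 then removes the triethylsilyl group and closes the cage to 28, which bypasses steps 15 to 17.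

Step 17. The titanium methylidene may fail to engage a carbonyl flanked by the fully substituted ketal carbon and the silyloxy methine, or prolonged heating may epimerise C2 through enolisation. The fallback is a two-stage Peterson olefination from 27 back to 28. Me3SiCH2Li with CeCl3 (THF, −78 °C), a small and weakly basic nucleophile, adds to the ketone to give the β-hydroxysilane F5, and KH (THF, 0 °C) triggers syn-elimination of silanolate to give 28.

Step 19. Facial selectivity may erode if a ketal oxygen also binds vanadium and changes the reactive conformer. The fallback replaces substrate control by reagent control and goes from 29 directly to 30: a Sharpless asymmetric epoxidation with Ti(Oi-Pr)4, D-(−)-diisopropyl tartrate and t-BuOOH (4 Å molecular sieves, CH2Cl2, −20 °C). This is the tartrate enantiomer for which the 2R alcohol is the fast-reacting, erythro-selective partner; no new compound arises.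

Further compounds
F1 | step 14 | (5R)-5-[(2S,3E)-4,8-dimethyl-2-(triethylsilyloxy)nona-3,7-dien-1-yl]-5-methyloxolan-2-one | O=C1CC[C@](C)(C[C@H](O[Si](CC)(CC)CC)/C=C(\C)CCC=C(C)C)O1
F2 | step 14 | tert-butyl{[(2R)-1-(2,5-dimethoxy-4-methylphenyl)but-3-yn-2-yl]oxy}dimethylsilane | C#C[C@H](O[Si](C)(C)C(C)(C)C)Cc1cc(OC)c(C)cc1OC
F3 | step 14 | {[(2R)-3-bromo-1-(2,5-dimethoxy-4-methylphenyl)but-3-en-2-yl]oxy}(tert-butyl)dimethylsilane | C=C(Br)[C@H](O[Si](C)(C)C(C)(C)C)Cc1cc(OC)c(C)cc1OC
F4 | step 14 | (2R,7R,9S,10E)-2-[(tert-butyldimethylsilyl)oxy]-1-(2,5-dimethoxy-4-methylphenyl)-7-hydroxy-7,11,15-trimethyl-3-methylidene-9-[(triethylsilyl)oxy]hexadeca-10,14-dien-4-one | C=C([C@H](O[Si](C)(C)C(C)(C)C)Cc1cc(OC)c(C)cc1OC)C(=O)CC[C@@](C)(O)C[C@H](O[Si](CC)(CC)CC)/C=C(\C)CCC=C(C)C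
F5 | step 17 | (2RS,3R)-3-[(tert-butyldimethylsilyl)oxy]-2-Cage-4-(2,5-dimethoxy-4-methylphenyl)-1-(trimethylsilyl)butan-2-ol | C[Si](C)(C)CC(O)([C@H](O[Si](C)(C)C(C)(C)C)Cc1cc(OC)c(C)cc1OC)[C@]12CC[C@](C)(C[C@@H](/C=C(\C)CCC=C(C)C)O1)O2
F0 | step 19 | none | none
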